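**Strategy.** Ring B is cut at C5–C10 and C8–C9, the two sigma bonds of a [4+2] cycloaddition. C5–C8, with the oxygens on C6 and C8 and the C8 methyl, map onto C3–C6, the 4-oxygen, the ring oxygen and the 6-methyl of a 3-alkyl-4-methoxy-6-methyl-2-pyrone. C9=C10 is the exocyclic enol ether of the preformed spiro-tetrahydrofuran, linked to the pyrone by the C4–C1 chain. One intramolecular pyrone Diels–Alder reaction closes rings A and B and sets C5, C8, C9 and C10 from the single Sharpless-derived stereocenter C13. The lactone bridge then delivers the 8β-hydroxyl and leaves C5 as carbon dioxide; the C13 alkyne closes the dihydrofuran last.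

Key step: step 13

Remark: labdane numbering is used (ring A C1–C5/C10, ring B C5–C10, C11–C13 and O in the tetrahydrofuran, C14–C16 and O in the dihydrofuran, C17 on C8, C20 on C10); ethyl 2-acetyl-3-methylbut-2-enoate (9) is taken as a catalogue compound.

Step 1
Reactants: 1 2-bromoprop-2-en-1-ol; 2 ethynyltrimethylsilane
Product: 3 2-[(trimethylsilyl)ethynyl]prop-2-en-1-ol
Conditions: Pd(PPh3)2Cl2 (2 mol%), CuI (4 mol%), iPr2NH, THF, rt
Reagents that add atoms: none
Why: Sonogashira coupling of a 2-bromoalkene with a terminal alkyne should give the conjugated enyne, the free allylic hydroxyl being tolerated and no stereocenter being formed.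

Step 2
Reactants: 3
Product: 4 [(2S)-2-[(trimethylsilyl)ethynyl]oxiran-2-yl]methanol
Conditions: Ti(OiPr)4 (10 mol%), L-(+)-diethyl tartrate (12 mol%), t-BuOOH, 4 Å MS, CH2Cl2, −20 °C
Reagents that add atoms: tert-butyl hydroperoxide, CC(C)(C)OO
Why: Sharpless asymmetric epoxidation of a 2-substituted allylic alcohol, in which the L-(+)-tartrate should deliver oxygen to the face that gives the (S)-epoxide (the sense known for 2-methylallyl alcohol) and so fix the later C13.

Step 3
Reactants: 4
Product: 5 (2S)-2-[(trimethylsilyl)ethynyl]hex-5-yne-1,2-diol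
Conditions: 3-bromoprop-1-yne, n-BuLi (2 equiv), TMEDA, Et2O/hexane, −78 °C; then 4 (pre-treated with n-BuLi, 1 equiv), −78 → 0 °C; aq. NH4Cl
Reagents that add atoms: 3-bromoprop-1-yne (as 1,3-dilithiopropyne), C#CCBr
Why: SN2 opening of the 2,2-disubstituted epoxide at its CH2 terminus by the sp3 carbon of the propargyl dianion (an organolithium, so no SN2' allene formation) leaves the C–O bond of the quaternary carbon intact, and a Payne shift would be degenerate, so the configuration is retained.

Step 4
Reactants: 5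
Product: 6 {[(4S)-4-(but-3-yn-1-yl)-2,2-dimethyl-1,3-dioxolan-4-yl]ethynyl}trimethylsilane
Conditions: 2,2-dimethoxypropane, PPTS (cat.), CH2Cl2, rt
Reagents that add atoms: 2,2-dimethoxypropane, COC(C)(C)OC
Why: acid-catalysed acetonide formation masks both hydroxyls, so that the terminal alkyne C–H is the only acidic site left.

Step 5
Reactants: 6
Product: 8 {[(4S)-4-(7-chlorohept-3-yn-1-yl)-2,2-dimethyl-1,3-dioxolan-4-yl]ethynyl}trimethylsilane, via lithium acetylide 7 (not isolated)
Conditions: n-BuLi, THF, −78 °C; then 1-chloro-3-iodopropane, DMPU, −78 °C → rt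
Reagents that add atoms: 1-chloro-3-iodopropane, ClCCCI
Why: alkylation of a lithium acetylide, chemoselective for the C–I over the C–Cl bond, installs C1–C3 of the tether.

Step 6
Reactants: 8; 9 ethyl 2-acetyl-3-methylbut-2-enoate
Product: 11 ethyl 2-acetyl-3,3-dimethyl-10-{(4S)-2,2-dimethyl-4-[(trimethylsilyl)ethynyl]-1,3-dioxolan-4-yl}dec-7-ynoate (C2 epimers), via organomagnesium chloride 10 (not isolated)
Conditions: Mg, THF, 60 °C; then 9, CuBr·SMe2 (10 mol%), −40 → 0 °C; aq. NH4Cl
Reagents that add atoms: none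
Why: copper-catalysed conjugate addition of the Grignard reagent to the doubly activated alkylidene β-keto ester should build the quaternary C4 with its two methyls, the new α-stereocenter being lost later.

Step 7
Reactants: 11
Product: 13 ethyl 2-(2-methyl-9-{(4S)-2,2-dimethyl-4-[(trimethylsilyl)ethynyl]-1,3-dioxolan-4-yl}non-6-yn-2-yl)-3,5-dioxohexanoate (tautomer and epimer mixture), via dilithium dienolate 12 (not isolated)
Conditions: LiN(iPr)2 (2.4 equiv), THF, −78 → 0 °C; then N-methoxy-N-methylacetamide, −78 → 0 °C; aq. NH4Cl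
Reagents that add atoms: N-methoxy-N-methylacetamide, CC(=O)N(C)OC
Why: γ-acylation of a β-keto ester dianion with an N-methoxy-N-methyl amide, whose chelated tetrahedral adduct prevents over-addition, gives the triketide needed for the pyrone.

Step 8
Reactants: 13
Product: 15 4-methoxy-6-methyl-3-(2-methyl-9-{(4S)-2,2-dimethyl-4-[(trimethylsilyl)ethynyl]-1,3-dioxolan-4-yl}non-6-yn-2-yl)-2H-pyran-2-one, via 4-hydroxy-2-pyrone 14 (not isolated)
Conditions: DBU, toluene, 110 °C; evaporation; Me2SO4, K2CO3, acetone, 50 °C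
Reagents that add atoms: dimethyl sulfate, COS(=O)(=O)OC
Why: base-mediated lactonisation of the 3,5-diketo ester gives the 4-hydroxy-2-pyrone, which is O-methylated at the 4-oxygen as is usual for 4-hydroxy-6-methyl-2-pyrones.

Step 9
Reactants: 15
Product: 16 3-{(10S)-10,11-dihydroxy-2-methyl-10-[(trimethylsilyl)ethynyl]undec-6-yn-2-yl}-4-methoxy-6-methyl-2H-pyran-2-one
Conditions: AcOH/H2O/THF (3:1:1), 50 °C
Reagents that add atoms: none
Why: acid hydrolysis of the isopropylidene ketal, to which the vinylogous ester of the pyrone and the C–Si bond should be stable.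

Step 10
Reactants: 16
Product: 17 (2S)-2-hydroxy-10-(4-methoxy-6-methyl-2-oxo-2H-pyran-3-yl)-10-methyl-2-[(trimethylsilyl)ethynyl]undec-5-yn-1-yl acetate (primary acetate of 16)
Conditions: Ac2O (1.1 equiv), pyridine, CH2Cl2, 0 °C
Reagents that add atoms: acetic anhydride, CC(=O)OC(C)=O
Why: selective acylation of the primary over the tertiary propargylic hydroxyl removes the competing oxygen nucleophile and enlarges the C16 arm on C13.

Step 11
Reactants: 17
Product: 18 [(2S,5E)-5-[1-iodo-5-(4-methoxy-6-methyl-2-oxo-2H-pyran-3-yl)-5-methylhexylidene]-2-[(trimethylsilyl)ethynyl]oxolan-2-yl]methyl acetate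
Conditions: I2, NaHCO3, MeCN, 0 °C, dark
Reagents that add atoms: iodine, II
Why: 5-exo-dig iodoetherification of a 4-alkyn-1-ol proceeds by anti addition, which places iodine trans to the ring oxygen and hence the tether carbon C1 cis to it.

Step 12
Reactants: 18
Product: 19 [(2S,5Z)-5-[6-(4-methoxy-6-methyl-2-oxo-2H-pyran-3-yl)-6-methylheptan-2-ylidene]-2-[(trimethylsilyl)ethynyl]oxolan-2-yl]methyl acetate
Conditions: MeZnCl, Pd(PPh3)4 (5 mol%), THF, 40 °C
Reagents that add atoms: methylzinc chloride, C[Zn]Cl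
Why: Negishi coupling of an alkenyl iodide goes with retention of geometry, so the new methyl (C20) stands cis to C11, as the C9/C10 relationship requires.

Step 13
Reactants: 19
Product: 20 cycloadduct: 16-acetoxy-9α,13-epoxy-6-methoxy-15-(trimethylsilyl)labd-6-en-14-yne whose extra 5β-carbonyl is lactonised onto the 8β-oxygen (bicyclo[2.2.2]octene lactone; 8α-CH3, 10β-CH3, 13S)
Conditions: toluene (0.005 M), BHT, Et3N (trace), sealed tube, 150 °C
Reagents that add atoms: none
Why: Intramolecular Diels–Alder reaction of a 2-pyrone: the pyrone carbons C3=C4–C5=C6 (labdane C5–C8) add suprafacially across the tethered enol ether C9=C10 in a concerted, asynchronous [4π+2π] process in which the electron-rich enol ether meets the lactone-conjugated diene in the inverse-demand sense. The closest known reactions are thermal intramolecular 2-pyrone cycloadditions with tethered alkenes, which give isolable bicyclo[2.2.2]octene lactones, and intermolecular pyrone–vinyl ether additions. Ring A is closed by the C5–C10 bond as the four-carbon tether C4–C1 folds into a fused cyclohexane (tether on the diene terminus, type 1 mode), and ring B by both new bonds as the cyclohexene of the lactone-bridged bicycle. C5 and C8 are fixed by the bridge itself (carbonyl and oxygen on the same, later β, face); the cis relation of C20 and C11 follows from the (Z) enol ether, and the endo placement of the ring oxygen together with the tether (the usual alkoxy-endo preference of pyrone–enol ether additions) puts C20 and C11 on the lactone face and the ether oxygen on the α face. The step needs face selectivity with respect to C13: the diene should pass the slim alkynyl group, anti to the acetoxymethyl arm, which gives the 9S,10S series. The temperature is kept below that of carbon dioxide extrusion, and the amine keeps the exocyclic enol ether from migrating.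

Step 14
Reactants: 20
Product: 22 7β-hydroxy-6,6-dimethoxy lactone (20 with C6=C7 converted into C6(OCH3)2–C7H(OH), hydroxyl on the lactone face), via methoxy epoxide 21 (not isolated)
Conditions: DMDO, acetone/MeOH (1:1), −40 → 0 °C
Reagents that add atoms: dimethyldioxirane, CC1(C)OO1; methanol, CO
Why: Rubottom-type epoxidation of the methyl enol ether from the open lactone face (the other face is screened by the endo ether oxygen and C1 of the C9–C10 bridge) and methanolysis of the alkoxy epoxide at C6 should set the 7β-hydroxyl and keep C6 masked as a ketal.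

Step 15
Reactants: 22
Product: 25 (5S,7R,8S,9S,10S,13S)-7β,8β,16-trihydroxy-9α,13-epoxylabd-14-yn-6-one, via lithium carboxylate 23 (not isolated), via keto acid 24 (not isolated)
Conditions: LiOH, THF/MeOH/H2O, 60 °C; then 2 M HCl to pH 1, 40 °C
Reagents that add atoms: water, O
Why: saponification opens the strained bridged lactone at the acyl carbon (C8–O retained) and removes the acetate and C-silyl groups while C6 is still a ketal, after which acid unmasks the ketone and the β-keto acid decarboxylates, the enol being protonated on the less hindered α face to give the trans ring fusion (5α-H), which is also the thermodynamic one.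

Step 16
Reactants: 25
Product: 26 (5S,7R,8S,9S,10S,13S)-7β,8β-dihydroxy-9α,13;15,16-diepoxylabd-14-en-6-one
Conditions: Mo(CO)6 (30 mol%), Et3N, Et2O, hν (350 nm), rt
Reagents that add atoms: none
Why: cycloisomerisation of a homopropargylic alcohol through a molybdenum vinylidene, the C16 hydroxyl adding 5-endo to C15, should give the 2,3-dihydrofuran under basic conditions without touching C13.

Step 17
Reactants: 26
Product: 27 (5S,7R,8S,9S,10S,13S)-7β-acetoxy-8β-hydroxy-9α,13;15,16-diepoxylabd-14-en-6-one (CNP0284584.1)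
Conditions: Ac2O, pyridine, DMAP (cat.), CH2Cl2, 0 °C → rt
Reagents that add atoms: acetic anhydride, CC(=O)OC(C)=O
Why: acylation of the secondary, equatorial 7β-hydroxyl, the tertiary 8-hydroxyl being inert and the basic medium preserving the enol ether.

**Compound list**

1 | 2-bromoprop-2-en-1-ol | C=C(Br)CO | starting material
2 | ethynyltrimethylsilane | C#C[Si](C)(C)C | starting material
3 | 2-[(trimethylsilyl)ethynyl]prop-2-en-1-ol | C=C(CO)C#C[Si](C)(C)C | intermediate
4 | [(2S)-2-[(trimethylsilyl)ethynyl]oxiran-2-yl]methanol | OC[C@@]1(C#C[Si](C)(C)C)CO1 | intermediate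
5 | (2S)-2-[(trimethylsilyl)ethynyl]hex-5-yne-1,2-diol | C#CCC[C@@](CO)(C#C[Si](C)(C)C)O | intermediate
6 | {[(4S)-4-(but-3-yn-1-yl)-2,2-dimethyl-1,3-dioxolan-4-yl]ethynyl}trimethylsilane | C#CCC[C@]1(C#C[Si](C)(C)C)COC(C)(C)O1 | intermediate
7 | lithium acetylide of 6 (not isolated) | [Li]C#CCC[C@]1(C#C[Si](C)(C)C)COC(C)(C)O1 | intermediate
8 | {[(4S)-4-(7-chlorohept-3-yn-1-yl)-2,2-dimethyl-1,3-dioxolan-4-yl]ethynyl}trimethylsilane | ClCCCC#CCC[C@]1(C#C[Si](C)(C)C)COC(C)(C)O1 | intermediate
9 | ethyl 2-acetyl-3-methylbut-2-enoate | CCOC(=O)C(C(C)=O)=C(C)C | starting material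
10 | organomagnesium chloride from 8 (not isolated) | Cl[Mg]CCCC#CCC[C@]1(C#C[Si](C)(C)C)COC(C)(C)O1 | intermediate
11 | ethyl 2-acetyl-3,3-dimethyl-10-{(4S)-2,2-dimethyl-4-[(trimethylsilyl)ethynyl]-1,3-dioxolan-4-yl}dec-7-ynoate (C2 epimers) | CCOC(=O)C(C(C)=O)C(C)(C)CCCC#CCC[C@]1(C#C[Si](C)(C)C)COC(C)(C)O1 | intermediate
12 | dilithium dienolate of 11 (not isolated) | CCOC(O[Li])=C(C(=C)O[Li])C(C)(C)CCCC#CCC[C@]1(C#C[Si](C)(C)C)COC(C)(C)O1 | intermediate
13 | ethyl 2-(2-methyl-9-{(4S)-2,2-dimethyl-4-[(trimethylsilyl)ethynyl]-1,3-dioxolan-4-yl}non-6-yn-2-yl)-3,5-dioxohexanoate | CCOC(=O)C(C(=O)CC(C)=O)C(C)(C)CCCC#CCC[C@]1(C#C[Si](C)(C)C)COC(C)(C)O1 | intermediate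
14 | 4-hydroxy-6-methyl-3-(2-methyl-9-{(4S)-2,2-dimethyl-4-[(trimethylsilyl)ethynyl]-1,3-dioxolan-4-yl}non-6-yn-2-yl)-2H-pyran-2-one (not isolated) | CC1=CC(O)=C(C(C)(C)CCCC#CCC[C@]2(C#C[Si](C)(C)C)COC(C)(C)O2)C(=O)O1 | intermediate
15 | 4-methoxy-6-methyl-3-(2-methyl-9-{(4S)-2,2-dimethyl-4-[(trimethylsilyl)ethynyl]-1,3-dioxolan-4-yl}non-6-yn-2-yl)-2H-pyran-2-one | COC1=C(C(C)(C)CCCC#CCC[C@]2(C#C[Si](C)(C)C)COC(C)(C)O2)C(=O)OC(C)=C1 | intermediate
16 | 3-{(10S)-10,11-dihydroxy-2-methyl-10-[(trimethylsilyl)ethynyl]undec-6-yn-2-yl}-4-methoxy-6-methyl-2H-pyran-2-one | COC1=C(C(C)(C)CCCC#CCC[C@@](CO)(C#C[Si](C)(C)C)O)C(=O)OC(C)=C1 | intermediate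
17 | (2S)-2-hydroxy-10-(4-methoxy-6-methyl-2-oxo-2H-pyran-3-yl)-10-methyl-2-[(trimethylsilyl)ethynyl]undec-5-yn-1-yl acetate | COC1=C(C(C)(C)CCCC#CCC[C@@](COC(C)=O)(C#C[Si](C)(C)C)O)C(=O)OC(C)=C1 | intermediate
18 | [(2S,5E)-5-[1-iodo-5-(4-methoxy-6-methyl-2-oxo-2H-pyran-3-yl)-5-methylhexylidene]-2-[(trimethylsilyl)ethynyl]oxolan-2-yl]methyl acetate | COC1=C(C(C)(C)CCC/C(I)=C2/CC[C@@](COC(C)=O)(C#C[Si](C)(C)C)O2)C(=O)OC(C)=C1 | intermediate
19 | [(2S,5Z)-5-[6-(4-methoxy-6-methyl-2-oxo-2H-pyran-3-yl)-6-methylheptan-2-ylidene]-2-[(trimethylsilyl)ethynyl]oxolan-2-yl]methyl acetate | COC1=C(C(C)(C)CCC/C(C)=C2/CC[C@@](COC(C)=O)(C#C[Si](C)(C)C)O2)C(=O)OC(C)=C1 | intermediate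
20 | cycloadduct: 16-acetoxy-9α,13-epoxy-6-methoxy-15-(trimethylsilyl)labd-6-en-14-yne with 5β-carbonyl lactonised onto the 8β-oxygen (13S) | C1=C(OC)[C@]2(C(=O)O3)C(C)(C)CCC[C@]2(C)[C@@]2(CC[C@@](COC(C)=O)(C#C[Si](C)(C)C)O2)[C@]13C | intermediate
21 | 6β,7β-epoxide of 20 (6-methoxy oxirane, not isolated) | O4[C@H]1[C@]4(OC)[C@]2(C(=O)O3)C(C)(C)CCC[C@]2(C)[C@@]2(CC[C@@](COC(C)=O)(C#C[Si](C)(C)C)O2)[C@]13C | intermediate
22 | 7β-hydroxy-6,6-dimethoxy lactone derived from 20 | O[C@H]1C(OC)(OC)[C@]2(C(=O)O3)C(C)(C)CCC[C@]2(C)[C@@]2(CC[C@@](COC(C)=O)(C#C[Si](C)(C)C)O2)[C@]13C | intermediate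
23 | lithium 7β,8β,16-trihydroxy-6,6-dimethoxy-9α,13-epoxylabd-14-yne-5β-carboxylate (13S, not isolated) | O[C@H]1C(OC)(OC)[C@]2(C(=O)O[Li])C(C)(C)CCC[C@]2(C)[C@@]2(CC[C@@](CO)(C#C)O2)[C@@]1(C)O | intermediate
24 | 7β,8β,16-trihydroxy-6-oxo-9α,13-epoxylabd-14-yne-5β-carboxylic acid (13S, not isolated) | O[C@H]1C(=O)[C@]2(C(=O)O)C(C)(C)CCC[C@]2(C)[C@@]2(CC[C@@](CO)(C#C)O2)[C@@]1(C)O | intermediate
25 | (5S,7R,8S,9S,10S,13S)-7β,8β,16-trihydroxy-9α,13-epoxylabd-14-yn-6-one | O[C@H]1C(=O)[C@H]2C(C)(C)CCC[C@]2(C)[C@@]2(CC[C@@](CO)(C#C)O2)[C@@]1(C)O | intermediate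
26 | (5S,7R,8S,9S,10S,13S)-7β,8β-dihydroxy-9α,13;15,16-diepoxylabd-14-en-6-one | O[C@H]1C(=O)[C@H]2C(C)(C)CCC[C@]2(C)[C@@]2(CC[C@@]3(C=COC3)O2)[C@@]1(C)O | intermediate
27 | (5S,7R,8S,9S,10S,13S)-7β-acetoxy-8β-hydroxy-9α,13;15,16-diepoxylabd-14-en-6-one (CNP0284584.1) | CC(=O)O[C@H]1C(=O)[C@H]2C(C)(C)CCC[C@]2(C)[C@@]2(CC[C@@]3(C=COC3)O2)[C@@]1(C)O | target

**Totals.** Total step count: 17. Longest linear sequence: 17 steps (from 1).

**Steps most likely to fail**

Step 13 (key step). The cycloaddition may be too slow below the temperature at which the bridged lactone loses carbon dioxide, because both partners are electron-rich and both new bonds join fully substituted carbons. The exocyclic enol ether may also migrate into the ring on heating, and discrimination between its two faces by C13 may be incomplete. The fallback closes the same bond pair as a hole-catalysed (cation-radical) Diels–Alder reaction instead of a thermal one. Compound 19 is treated with (4-BrC6H4)3N·SbCl6 (5 mol%) and 2,6-di-tert-butylpyridine in CH2Cl2 at −20 °C, or with Ru(bpz)3(PF6)2 under visible light. One-electron oxidation of the tetrasubstituted enol ether gives a radical cation that is attacked at C10 by the nucleophilic pyrone carbon (C5); the distonic intermediate then closes C8–C9 before back electron transfer. The fallback sets out from 19 and comes back at 20, and no new compound is made (F0).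

Step 12. The β-iodo enol ether may be lost before coupling (protodeiodination or hydrolysis on handling), and the alkenylpalladium intermediate may eliminate the β-alkoxide back to the alkyne. The fallback sets out from 17: bromoetherification (NBS, NaHCO3, MeCN, 0 °C) should give the more robust [(2S,5E)-5-[1-bromo-5-(4-methoxy-6-methyl-2-oxo-2H-pyran-3-yl)-5-methylhexylidene]-2-[(trimethylsilyl)ethynyl]oxolan-2-yl]methyl acetate F1. This is methylated by a Suzuki–Miyaura coupling with trimethylboroxine (Pd(dppf)Cl2, K3PO4, dioxane, 80 °C) under zinc-free, basic conditions, and the route is rejoined at 19.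

Step 15. Hydroxide may not reach the lactone carbonyl, which is flanked by the quaternary C4, C5 and C10, and forcing conditions invite cleavage of ring B (retro-aldol at C7–C8) once the ketone is free. The fallback sets out from 22 and uses hydride instead of hydroxide. (i-Bu)2AlH (CH2Cl2, −78 °C) should reduce the lactone to the bridged lactol F2 (the lactone carbonyl of 22 as CH(OH), the 16-acetate cleaved to the alcohol). 2 M HCl in THF then hydrolyses the ketal and opens the lactol to 5β-formyl-7β,8β,16-trihydroxy-15-(trimethylsilyl)-9α,13-epoxylabd-14-yn-6-one F3. The formyl group of this non-enolisable β-keto aldehyde is removed with K2CO3 in MeOH at 0 °C (retro-Claisen deformylation, which also cleaves the C–Si bond), and the route is rejoined at 25.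

Further compounds
F0 | step 13 | none | none
F1 | step 12 | [(2S,5E)-5-[1-bromo-5-(4-methoxy-6-methyl-2-oxo-2H-pyran-3-yl)-5-methylhexylidene]-2-[(trimethylsilyl)ethynyl]oxolan-2-yl]methyl acetate | COC1=C(C(C)(C)CCC/C(Br)=C2/CC[C@@](COC(C)=O)(C#C[Si](C)(C)C)O2)C(=O)OC(C)=C1
F2 | step 15 | bridged lactol: 22 with the lactone carbonyl reduced to CH(OH) and the 16-acetate cleaved (lactol epimers) | O[C@H]1C(OC)(OC)[C@]2(C(O)O3)C(C)(C)CCC[C@]2(C)[C@@]2(CC[C@@](CO)(C#C[Si](C)(C)C)O2)[C@]13C
F3 | step 15 | 5β-formyl-7β,8β,16-trihydroxy-15-(trimethylsilyl)-9α,13-epoxylabd-14-yn-6-one (13S) | O[C@H]1C(=O)[C@]2(C=O)C(C)(C)CCC[C@]2(C)[C@@]2(CC[C@@](CO)(C#C[Si](C)(C)C)O2)[C@@]1(C)O
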